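Numbering: C1 (quaternary, CH3), C2, C3, C4 (carbinol, isopropyl), C5 (ring-fusion CH), C6 (acyloxy), C7, C8(CH3)=C9, C10. Ring A is C1–C5, ring B is C1/C5–C10, and β is the face of the C1 methyl group. Azulene locants 8a, 1, 2, 3, 3a, 4, 5, 6, 7, 8 in the names stand for C1–C10.
Cuts, in retrosynthetic order: the acyl–O6 bond of the salicylate; C8–CH3 back to C8–CO2Me; the C6–H and C5–H bonds back to a C5=C6 enol ether; the C4–isopropyl bond back to a C4 ketone; last, C7–C8 and C1–C10 of ring B.
Enabling feature: in ring B the C8=C9 alkene, the single C7 methylene, the oxygen on C6 and the C10–C1 bond to the quaternary carbon are the imprint of a cyclohepta-1,4-diene. Its second alkene (C5=C6) is an enol ether, so ring B is what a cis-divinylcyclopropane C6–C7–C8 becomes after a [3,3] shift.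
Forward: ring A is bought as 3-methylcyclopentenone and given a 1-siloxyvinyl arm (C6=C7). Ring B is closed onto it in one operation by vinylcarbenoid cyclopropanation and Cope rearrangement. C4, C5 and C6 are then adjusted, the ester is taken down to the methyl group, and O6 is acylated last.
Stereochemistry: C1 comes from the chiral dirhodium catalyst, relayed through the boat-shaped Cope transition state. C4 comes from organocerium addition anti to the angular methyl group, C5 from equilibration to the trans-fused ketol, and C6 from hydride delivery by the 4β-hydroxyl group.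

Key step: step 7

Assumption: Rh2(S-DOSP)4 is taken to deliver the (1S,2R)-configured cyclopropane, the one that relays to (R)-C1; if the first experiment shows the opposite sense, Rh2(R-DOSP)4 is used and nothing else in the route changes.

Step 1
Reactants: 1 3-methylcyclopent-2-en-1-one
Product: 2 2-iodo-3-methylcyclopent-2-en-1-one
Conditions: I2, pyridine, CH2Cl2, 0 °C to rt
Reagents that add atoms: iodine, SMILES [I][I]
Why: α-Iodination of an enone with iodine and pyridine (Baylis–Hillman-type conjugate addition of pyridine, iodination of the enolate, loss of pyridinium) halogenates only the α-vinylic carbon, the future C5, and creates no stereocentre.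

Step 2
Reactants: 2 2-iodo-3-methylcyclopent-2-en-1-one; 3 tributyl(1-ethoxyvinyl)stannane
Product: 5 2-acetyl-3-methylcyclopent-2-en-1-one, via ethoxyvinyl enone 4 (not isolated)
Conditions: PdCl2(PPh3)2 (5 mol %), CuI (10 mol %), DMF, 60 °C; then 1 M HCl, THF, rt
Reagents that add atoms: water, SMILES O
Why: The Stille coupling of α-iodoenones with 1-ethoxyvinylstannanes is a standard way to bring in a masked acetyl group (CuI speeds up transmetalation at the hindered carbon), and dilute acid then hydrolyses the enol ether of 4 to the methyl ketone while the tetrasubstituted enone is left alone.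

Step 3
Reactants: 5 2-acetyl-3-methylcyclopent-2-en-1-one
Product: 7 2-[1-(tert-butyldimethylsilyloxy)vinyl]-3-methylcyclopent-2-en-1-one, via lithium enolate 6 (not isolated)
Conditions: LiN(iPr)2, THF, −78 °C (5 added to the base); then tBuMe2SiOTf, −78 °C
Reagents that add atoms: tert-butyldimethylsilyl trifluoromethanesulfonate, SMILES CC(C)(C)[Si](C)(C)OS(=O)(=O)C(F)(F)F
Why: Kinetic enolate formation followed by O-silylation: the hindered amide should take a proton from the exposed acetyl methyl group rather than from the ring CH2 next to C4 or from the γ positions, and the hard, fast silyl triflate fixes enolate 6 on oxygen before proton exchange can move the charge, which gives the cross-conjugated 2-siloxydiene.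

Step 4
Reactants: 8 methyl acetoacetate
Product: 9 methyl 2-diazo-3-oxobutanoate
Conditions: 4-acetamidobenzenesulfonyl azide, Et3N, MeCN, 0 °C to rt
Reagents that add atoms: 4-acetamidobenzenesulfonyl azide, SMILES CC(=O)Nc1ccc(cc1)S(=O)(=O)N=[N+]=[N-]
Why: Regitz diazo transfer from a sulfonyl azide to the doubly activated methylene group of a β-keto ester is dependable under mild amine base.

Step 5
Reactants: 9 methyl 2-diazo-3-oxobutanoate
Product: 10 methyl 2-diazo-3-hydroxybutanoate (racemic)
Conditions: NaBH4, MeOH, 0 °C
Reagents that add atoms: none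
Why: Sodium borohydride reduces the ketone chemoselectively because the diazo ester is inert to it, and the carbinol stereocentre, formed as a racemate, is removed in the next step.

Step 6
Reactants: 10 methyl 2-diazo-3-hydroxybutanoate
Product: 11 methyl 2-diazobut-3-enoate
Conditions: POCl3, Et3N, CH2Cl2, 0 °C
Reagents that add atoms: none
Why: Dehydration of an α-diazo-β-hydroxy ester through its dichlorophosphate (E2 elimination) is the established access to vinyldiazoacetates, and 11 is kept cold and used at once because it slowly closes to a pyrazole.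

Step 7
Reactants: 7 2-[1-(tert-butyldimethylsilyloxy)vinyl]-3-methylcyclopent-2-en-1-one; 11 methyl 2-diazobut-3-enoate
Product: 13 methyl (8aR)-4-(tert-butyldimethylsilyloxy)-8a-methyl-3-oxo-1,2,3,5,8,8a-hexahydroazulene-6-carboxylate, via cis-divinylcyclopropane 12 (not isolated)
Conditions: Rh2(S-DOSP)4, dirhodium tetrakis[(S)-N-(4-dodecylbenzenesulfonyl)prolinate] (1 mol %), hexane, −20 °C, 11 (2 equiv) added over 2 h; then 60 °C
Reagents that add atoms: none
Why: Loss of N2 from 11 on the dirhodium catalyst gives a donor/acceptor vinylcarbenoid that adds in a concerted, asynchronous way to the terminal, oxygen-activated C6=C7 alkene of 7, and the cis-divinylcyclopropane 12 then undergoes a boat-shaped [3,3] shift in which C1–C10 forms while the C6–C8 bond, weakened by the siloxy donor on C6 and the ester acceptor on C8, breaks. The closest known reaction type is the tandem cyclopropanation/Cope rearrangement (formal [4+3] cycloaddition) of vinyldiazoacetates with 2-siloxydienes and with dienes whose far terminus is fully substituted. Ring B is closed by sigmatropic expansion of the three-membered ring to a cyclohepta-1,4-diene, three atoms coming from the carbenoid and four from the diene, and not by an ionic cyclisation. The only lasting stereocentre, C1, is set by chirality transfer: the prolinate ligands fix C6 and C8 in 12, and the endo boat, the only geometry that leads to two cis ring alkenes, lets C10 reach just one face of C1. Site selectivity for the enol ether alkene over the tetrasubstituted, carbonyl-deactivated C1=C5 alkene and over the ketone oxygen rests on the electrophilic and bulky nature of the carbenoid, attack at the carbenoid carbon rather than at the vinyl terminus is favoured by the hydrocarbon solvent and the small methyl ester, and any trans-divinyl isomer can be fed back by reversible opening of the donor–acceptor cyclopropane. The C1 methyl group points inward in the boat and slows the shift, hence the final warming.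

Step 8
Reactants: 13 methyl (8aR)-4-(tert-butyldimethylsilyloxy)-8a-methyl-3-oxo-1,2,3,5,8,8a-hexahydroazulene-6-carboxylate
Product: 14 methyl (3R,8aR)-4-(tert-butyldimethylsilyloxy)-3-hydroxy-3-isopropyl-8a-methyl-1,2,3,5,8,8a-hexahydroazulene-6-carboxylate (4β-OH; 4α-isopropyl)
Conditions: iPrMgCl, CeCl3, THF, −78 °C; aqueous NaHCO3 quench, product used at once
Reagents that add atoms: isopropylmagnesium chloride, SMILES CC(C)[Mg]Cl
Why: Organocerium 1,2-addition: the weakly basic, oxophilic reagent adds to the C4 ketone faster than it enolises C3, reduces the carbonyl or touches the hindered enoate at −78 °C, it approaches ring A from the α face because the angular C1 methyl group stands pseudoaxial over the β face, which sets 4β-OH and 4α-isopropyl, and the poorly nucleophilic cerium alkoxide should not start a silyl shift from O6 to O4.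

Step 9
Reactants: 14 methyl (3R,8aR)-4-(tert-butyldimethylsilyloxy)-3-hydroxy-3-isopropyl-8a-methyl-1,2,3,5,8,8a-hexahydroazulene-6-carboxylate
Product: 16 methyl (3R,3aR,8aR)-3-hydroxy-3-isopropyl-8a-methyl-4-oxo-1,2,3,3a,4,5,8,8a-octahydroazulene-6-carboxylate (trans-fused; 5α-H), via cis-fused ketol 15 (not isolated)
Conditions: Bu4NF, AcOH (1 equiv each), THF, 0 °C; then DBU (0.2 equiv), rt
Reagents that add atoms: none
Why: Fluoride cleavage of the enol silane under acetate buffering (no acid, so the tertiary allylic alcohol cannot ionise) frees the C6 ketone, kinetic protonation of C5 on the face away from the isopropyl group should first give the cis-fused 15, and base-catalysed α-epimerisation with DBU then moves C5 to the trans-fused 16, favoured because C6 lies anti to the isopropyl group and within hydrogen-bond reach of the 4β-OH, the step being placed while C8 still carries the ester so that the C8=C9 alkene stays anchored in conjugation.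

Step 10
Reactants: 16 methyl (3R,3aR,8aR)-3-hydroxy-3-isopropyl-8a-methyl-4-oxo-1,2,3,3a,4,5,8,8a-octahydroazulene-6-carboxylate
Product: 17 methyl (3R,3aS,4S,8aR)-3,4-dihydroxy-3-isopropyl-8a-methyl-1,2,3,3a,4,5,8,8a-octahydroazulene-6-carboxylate (6α-OH)
Conditions: Me4NBH(OAc)3, MeCN–AcOH (1:1), −20 to 0 °C
Reagents that add atoms: none
Why: Evans–Saksena reduction: the 4β-hydroxyl group displaces an acetate from boron and the tethered hydride is passed to the β face of the C6 carbonyl through a chair-like six-membered transition state, which gives the 6α-alcohol (anti 1,3-diol), while the enoate, which cannot bind the reagent, is not reduced.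

Step 11
Reactants: 17 methyl (3R,3aS,4S,8aR)-3,4-dihydroxy-3-isopropyl-8a-methyl-1,2,3,3a,4,5,8,8a-octahydroazulene-6-carboxylate
Product: 18 (3R,3aS,4S,8aR)-6-(hydroxymethyl)-3-isopropyl-8a-methyl-1,2,3,3a,4,5,8,8a-octahydroazulene-3,4-diol
Conditions: iBu2AlH (5 equiv), CH2Cl2, −78 to 0 °C
Reagents that add atoms: none
Why: iBu2AlH reduces α,β-unsaturated esters cleanly in the 1,2 sense to allylic alcohols once the two hydroxyl groups have been converted to aluminium alkoxides, and no stereocentre is affected.

Step 12
Reactants: 18 (3R,3aS,4S,8aR)-6-(hydroxymethyl)-3-isopropyl-8a-methyl-1,2,3,3a,4,5,8,8a-octahydroazulene-3,4-diol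
Product: 19 (3R,3aS,4S,8aR)-6-(chloromethyl)-3-isopropyl-8a-methyl-1,2,3,3a,4,5,8,8a-octahydroazulene-3,4-diol
Conditions: N-chlorosuccinimide, Me2S, CH2Cl2, −20 to 0 °C
Reagents that add atoms: N-chlorosuccinimide, SMILES O=C1CCC(=O)N1Cl
Why: Corey–Kim chlorination without added base: only the alkoxysulfonium salt of the primary allylic alcohol is displaced by chloride (SN2), whereas those of the hindered secondary and tertiary alcohols revert on work-up, so that the diol needs no protection.

Step 13
Reactants: 19 (3R,3aS,4S,8aR)-6-(chloromethyl)-3-isopropyl-8a-methyl-1,2,3,3a,4,5,8,8a-octahydroazulene-3,4-diol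
Product: 20 (3R,3aS,4S,8aR)-3-isopropyl-6,8a-dimethyl-1,2,3,3a,4,5,8,8a-octahydroazulene-3,4-diol
Conditions: LiEt3BH (4 equiv), THF, 0 °C to rt
Reagents that add atoms: none
Why: Hydride displacement (SN2) of a primary allylic chloride by LiEt3BH occurs at the unhindered CH2 carbon without allylic transposition, which turns the former ester carbon into the C8 methyl group and keeps the C8=C9 alkene in place.

Step 14
Reactants: 20 (3R,3aS,4S,8aR)-3-isopropyl-6,8a-dimethyl-1,2,3,3a,4,5,8,8a-octahydroazulene-3,4-diol; 21 2-acetoxybenzoyl chloride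
Product: 22 (3R,3aS,4S,8aR)-3-hydroxy-3-isopropyl-6,8a-dimethyl-1,2,3,3a,4,5,8,8a-octahydroazulen-4-yl 2-acetoxybenzoate
Conditions: Et3N, DMAP (10 mol %), CH2Cl2, 0 °C to rt
Reagents that add atoms: none
Why: DMAP-catalysed acylation with the acid chloride takes the secondary 6α-OH only, the tertiary 4β-OH being too hindered to react, the acetate on the phenol prevents self-acylation of the reagent, and C6 keeps its configuration because only its O–H bond is broken.

Step 15
Reactants: 22 (3R,3aS,4S,8aR)-3-hydroxy-3-isopropyl-6,8a-dimethyl-1,2,3,3a,4,5,8,8a-octahydroazulen-4-yl 2-acetoxybenzoate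
Product: 23 (3R,3aS,4S,8aR)-3-hydroxy-3-isopropyl-6,8a-dimethyl-1,2,3,3a,4,5,8,8a-octahydroazulen-4-yl 2-hydroxybenzoate (CNP0379621.1)
Conditions: K2CO3 (0.2 equiv), MeOH, 0 °C
Reagents that add atoms: none
Why: Base-catalysed transesterification (Zemplén-type methanolysis) removes the aryl acetate, a far better acyl donor than the hindered salicylate ester that becomes deactivated as its phenoxide, and leaves the four stereocentres and the alkene untouched.

Compound list
1 | 3-methylcyclopent-2-en-1-one | CC1=CC(=O)CC1 | starting material
2 | 2-iodo-3-methylcyclopent-2-en-1-one | IC1=C(C)CCC1=O | intermediate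
3 | tributyl(1-ethoxyvinyl)stannane | CCCC[Sn](CCCC)(CCCC)C(=C)OCC | starting material
4 | 2-(1-ethoxyvinyl)-3-methylcyclopent-2-en-1-one | CCOC(=C)C1=C(C)CCC1=O | intermediate
5 | 2-acetyl-3-methylcyclopent-2-en-1-one | CC(=O)C1=C(C)CCC1=O | intermediate
6 | lithium 1-(2-methyl-5-oxocyclopent-1-en-1-yl)ethen-1-olate | [Li+].[O-]C(=C)C1=C(C)CCC1=O | intermediate
7 | 2-[1-(tert-butyldimethylsilyloxy)vinyl]-3-methylcyclopent-2-en-1-one | CC1=C(C(=C)O[Si](C)(C)C(C)(C)C)C(=O)CC1 | intermediate
8 | methyl acetoacetate | COC(=O)CC(C)=O | starting material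
9 | methyl 2-diazo-3-oxobutanoate | COC(=O)C(=[N+]=[N-])C(C)=O | intermediate
10 | methyl 2-diazo-3-hydroxybutanoate (racemic) | COC(=O)C(=[N+]=[N-])C(C)O | intermediate
11 | methyl 2-diazobut-3-enoate | COC(=O)C(=[N+]=[N-])C=C | intermediate
12 | methyl (1S,2R)-2-(tert-butyldimethylsilyloxy)-2-(2-methyl-5-oxocyclopent-1-en-1-yl)-1-vinylcyclopropane-1-carboxylate (vinyl and cyclopentenyl cis) | COC(=O)[C@]1(C=C)C[C@@]1(O[Si](C)(C)C(C)(C)C)C2=C(C)CCC2=O | intermediate
13 | methyl (8aR)-4-(tert-butyldimethylsilyloxy)-8a-methyl-3-oxo-1,2,3,5,8,8a-hexahydroazulene-6-carboxylate (C4 ketone, C5=C6 enol silane, C8 ester, C8=C9) | COC(=O)C1=CC[C@@]2(C)CCC(=O)C2=C(O[Si](C)(C)C(C)(C)C)C1 | intermediate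
14 | methyl (3R,8aR)-4-(tert-butyldimethylsilyloxy)-3-hydroxy-3-isopropyl-8a-methyl-1,2,3,5,8,8a-hexahydroazulene-6-carboxylate (4β-OH) | COC(=O)C1=CC[C@@]2(C)CC[C@@](O)(C(C)C)C2=C(O[Si](C)(C)C(C)(C)C)C1 | intermediate
15 | methyl (3R,3aS,8aR)-3-hydroxy-3-isopropyl-8a-methyl-4-oxo-1,2,3,3a,4,5,8,8a-octahydroazulene-6-carboxylate (cis-fused, 5β-H) | COC(=O)C1=CC[C@@]2(C)CC[C@@](O)(C(C)C)[C@H]2C(=O)C1 | intermediate
16 | methyl (3R,3aR,8aR)-3-hydroxy-3-isopropyl-8a-methyl-4-oxo-1,2,3,3a,4,5,8,8a-octahydroazulene-6-carboxylate (trans-fused, 5α-H) | COC(=O)C1=CC[C@@]2(C)CC[C@@](O)(C(C)C)[C@@H]2C(=O)C1 | intermediate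
17 | methyl (3R,3aS,4S,8aR)-3,4-dihydroxy-3-isopropyl-8a-methyl-1,2,3,3a,4,5,8,8a-octahydroazulene-6-carboxylate | COC(=O)C1=CC[C@@]2(C)CC[C@@](O)(C(C)C)[C@@H]2[C@@H](O)C1 | intermediate
18 | (3R,3aS,4S,8aR)-6-(hydroxymethyl)-3-isopropyl-8a-methyl-1,2,3,3a,4,5,8,8a-octahydroazulene-3,4-diol | OCC1=CC[C@@]2(C)CC[C@@](O)(C(C)C)[C@@H]2[C@@H](O)C1 | intermediate
19 | (3R,3aS,4S,8aR)-6-(chloromethyl)-3-isopropyl-8a-methyl-1,2,3,3a,4,5,8,8a-octahydroazulene-3,4-diol | ClCC1=CC[C@@]2(C)CC[C@@](O)(C(C)C)[C@@H]2[C@@H](O)C1 | intermediate
20 | (3R,3aS,4S,8aR)-3-isopropyl-6,8a-dimethyl-1,2,3,3a,4,5,8,8a-octahydroazulene-3,4-diol | CC1=CC[C@@]2(C)CC[C@@](O)(C(C)C)[C@@H]2[C@@H](O)C1 | intermediate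
21 | 2-acetoxybenzoyl chloride | CC(=O)Oc1ccccc1C(Cl)=O | starting material
22 | (3R,3aS,4S,8aR)-3-hydroxy-3-isopropyl-6,8a-dimethyl-1,2,3,3a,4,5,8,8a-octahydroazulen-4-yl 2-acetoxybenzoate | CC1=CC[C@@]2(C)CC[C@@](O)(C(C)C)[C@@H]2[C@@H](OC(=O)c2ccccc2OC(C)=O)C1 | intermediate
23 | (3R,3aS,4S,8aR)-3-hydroxy-3-isopropyl-6,8a-dimethyl-1,2,3,3a,4,5,8,8a-octahydroazulen-4-yl 2-hydroxybenzoate | CC1=CC[C@@]2(C)CC[C@@](O)(C(C)C)[C@@H]2[C@@H](OC(=O)c2ccccc2O)C1 | target

Total step count: 15. Longest linear sequence: 12 steps (1 to 23 through steps 1–3 and 7–15; the branch from 8 through steps 4–6 and 7–15 is equally long).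

Steps most likely to fail

**Step 9.**
- What may go wrong: enolisation towards the doubly activated C7 is faster than towards the hindered C5. The C8=C9 alkene may therefore slide into conjugation with the new ketone before the ring fusion has equilibrated. The ketol may also open by retro-aldol cleavage of C4–C5 or lose water through the C5 enolate.
- Fallback (from 14, back at 16): the alkene shift is accepted and then undone kinetically. After the buffered desilylation the crude ketol 15 is warmed with DBU in toluene until ring fusion and alkene position are both at equilibrium, which should collect the material as the trans-fused C7=C8 ene-keto ester F1.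
- KN(SiMe3)2 (2.2 equiv, THF, −78 °C) then removes the hydroxyl proton and a γ proton from C9 to give the extended dipotassium dienolate F2. C5–H is spared because it is tertiary, flanked by two fully substituted carbons and next to the alkoxide.
- Inverse quench into cold AcOH–THF protonates F2 at the α carbon C7 (kinetic deconjugative protonation). This restores the C8=C9 alkene and delivers 16 for immediate reduction in step 10.

**Step 7.**
- What may go wrong: loss of 11 by electrocyclisation before it meets the catalyst; attack of the nucleophilic enol silane at the vinyl terminus of the carbenoid; heterolytic opening of the donor–acceptor cyclopropane with silyl transfer before the sterically slowed Cope shift; and weak enantio-induction on a 1,1-disubstituted alkene.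
- Fallback (from 2, back at 13): the donor oxygen is left out of the cycloaddition and put in afterwards. Stille coupling of 2 with tributyl(vinyl)stannane gives 3-methyl-2-vinylcyclopent-2-en-1-one F3. Its monosubstituted vinyl group belongs to the best substrate class for donor/acceptor carbenoids, and the cyclopropane derived from it carries no donor and cannot ionise.
- With 11 and the same catalyst the cis-divinylcyclopropane F4 should form and, on heating in toluene, rearrange to the dienone ester F5 (same two bonds, same ring).
- Weitz–Scheffer epoxidation (H2O2, NaOH, MeOH, 0 °C) of the more electrophilic enone alkene gives the 5,6-epoxy ketone F6. Isomerisation with Pd(PPh3)4 and 1,2-bis(diphenylphosphino)ethane (zerovalent palladium, a known reaction of α,β-epoxy ketones) gives the enolised β-diketone F7. tBuMe2SiOTf/Et3N then silylates the enol oxygen on C6 and rejoins the route at 13.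

**Step 3.**
- What may go wrong: deprotonation at the ring CH2 next to C4 or at the doubly activated γ positions instead of the acetyl methyl group, and proton exchange between enolate and unreacted ketone before silylation.
- Fallback (from 4, back at 13): the enolisation is avoided altogether. Compound 4 is isolated by leaving out the acid treatment of step 2 and serves as the diene itself.
- With 11 and Rh2(S-DOSP)4 it should give, through the ethoxy-substituted divinylcyclopropane F8, the vinylogous ethyl ester F9. 1 M HCl in THF hydrolyses this to the enolised β-diketone F7, and O-silylation (tBuMe2SiOTf, Et3N) returns to 13.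

Further compounds
F1 | step 9 | C7=C8 conjugated isomer of ketol 16 (trans-fused, 4β-OH, 5α-H; methyl ester on C8) | COC(=O)C1=CC(=O)[C@H]2[C@](O)(C(C)C)CC[C@]2(C)CC1
F2 | step 9 | dipotassium salt of the C6=C7/C8=C9 dienolate and 4-alkoxide of 16 | COC(=O)C1=CC[C@@]2(C)CC[C@@]([O-])(C(C)C)[C@@H]2C([O-])=C1.[K+].[K+]
F3 | step 7 | 3-methyl-2-vinylcyclopent-2-en-1-one | C=CC1=C(C)CCC1=O
F4 | step 7 | methyl 2-(2-methyl-5-oxocyclopent-1-en-1-yl)-1-vinylcyclopropane-1-carboxylate (vinyl and cyclopentenyl cis) | COC(=O)[C@]1(C=C)C[C@H]1C2=C(C)CCC2=O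
F5 | step 7 | methyl (8aR)-8a-methyl-3-oxo-1,2,3,5,8,8a-hexahydroazulene-6-carboxylate | COC(=O)C1=CC[C@@]2(C)CCC(=O)C2=CC1
F6 | step 7 | 5,6-epoxide of F5 (either epoxide face) | COC(=O)C1=CC[C@@]2(C)CCC(=O)C23OC3C1
F7 | step 7 | methyl (8aR)-4-hydroxy-8a-methyl-3-oxo-1,2,3,5,8,8a-hexahydroazulene-6-carboxylate (enol form of the C4/C6 diketone) | COC(=O)C1=CC[C@@]2(C)CCC(=O)C2=C(O)C1
F8 | step 3 | methyl (1S,2R)-2-ethoxy-2-(2-methyl-5-oxocyclopent-1-en-1-yl)-1-vinylcyclopropane-1-carboxylate | COC(=O)[C@]1(C=C)C[C@@]1(OCC)C2=C(C)CCC2=O
F9 | step 3 | methyl (8aR)-4-ethoxy-8a-methyl-3-oxo-1,2,3,5,8,8a-hexahydroazulene-6-carboxylate | COC(=O)C1=CC[C@@]2(C)CCC(=O)C2=C(OCC)C1
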